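Over 5.0 d these flasks receive equal charges and differ in when substrate and first nucleophile enter.

    substrate → intermediate (k1 = 0.131 h⁻¹)
    first nucleophile + intermediate → target (k2 = 161 M⁻¹ h⁻¹)
    second nucleophile + intermediate → other capture product (k3 = 1260 M⁻¹ h⁻¹)
    intermediate → solvolysis product (k4 = 2.87 h⁻¹)
    first nucleophile ⇌ dormant form (K5 = 2.5, k5 = 0.527 h⁻¹)
    intermediate → side product (k6 = 0.0368 h⁻¹)
    gas ⇌ second nucleophile, rate k7*(csat - [second nucleophile]) (k7 = 4.03 h⁻¹, csat = 5.6 mM)

common to all: gas 5.6 mM (held); time 5.0 d
- blue: substrate 0.050 M (fed, over 25 h); first nucleophile 0.700 equiv; all else is in the flask from the start; the feed brings no volume worth counting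
- grey: substrate 0.050 M; first nucleophile 0.700 equiv (fed, over 25 h); all else is in the flask from the start; the feed brings no volume worth counting
- teal: substrate 0.050 M; first nucleophile 0.700 equiv; everything together at the start

- at the start none of second nucleophile is dissolved
- run time (blue): 5.0 d

- the best flask by amount of target, in percent of the substrate charged; "all alike" if 1.5 percentage points covers them all (blue / grey / teal / all alike)
- amount of target at the end, in percent of the substrate charged, blue
- amount of target at the end, in percent of the substrate charged, grey
- amount of target at the end, in percent of the substrate charged, teal

Reckoned by hand, the making of intermediate and its capture by first nucleophile, taken by themselves, let target reach 0.700 of the substrate charged, the ratio of the charges. Now add the other exits. Second nucleophile, taken at saturation, makes its capture pseudo-first-order, and with solvolysis and the side step intermediate leaves by these routes at 9.96 h⁻¹. First nucleophile as charged captures at 5.63 h⁻¹, so the share going to target falls to 36.1%. Intermediate has a half-life of 0.0445 h, shorter than the 5.29 h half-life of substrate, so target is reckoned as this share of the substrate turned over.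

The dormant form comes last. It leaves 28.6% of first nucleophile free, with a relaxation half-life of 0.939 h, shorter than that of substrate. Capture drops to 1.61 h⁻¹, and the result is the equilibrium share 13.9%: the fraction of intermediate reaching target when the charge of first nucleophile, none of it yet spent, stands at equilibrium with dormant form and second nucleophile stands at saturation. This is the zero of the scale.

Blue, with substrate fed over 25 h, longer than that relaxation, sits near the zero. Spending first nucleophile on target lowers the share in blue as the run proceeds, and the mean of its reckoned first and last values is 12.7%. Teal gets an early window, reckoned as a weight: substrate turnover set against the relaxation of first nucleophile gives 0.151, and this weight on the gap between the starting and equilibrium shares adds 3.3 percentage points to the mean above, giving 16.0% for teal. Grey is reckoned at one moment, the mean substrate lifetime of 7.63 h, when it has received 30.5% of its first nucleophile, so its capture is taken to shrink by that factor and its share comes to 4.70%. That ranks teal first, above the other flasks.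

The forecast, holding that “Grey has little nucleophile while most substrate reacts”, named teal best, with 13.1% for blue, 5.7% for grey and 16.5% for teal, each above this reckoning.

The flasks give 13.0% in blue, 5.80% in grey and 16.5% in teal, with teal best; blue stands 0.90 points under the equilibrium share 13.9%, and grey 1.1 points over its reckoned share. At 1.04 d, the end of the feed, grey held 5.30% of target with 3.78% of substrate left, while blue held 9.47% with 29.4% left. The neighbour of teal with 2.80 equiv of first nucleophile, reckoned as teal was, has an equilibrium share of 39.3% and a mean share of 37.5%; its early window adds 4.5 points, which makes 42.0%, and that flask ends at 43.8% of target.

All constants come from no measurement; what happens was integrated by code.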